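## Retrosynthetic overview
1. The furan is the only ring built, and it is made last. Cutting O1–C2 and C3–C3a gives terminal aryl alkyne 10 and 4-iodoresorcinol 11 (domino Sonogashira / 5-endo-dig closure).
2. Alkyne 10 comes from the hindered benzaldehyde 7 by one-carbon homologation.
3. Both prenyl C–C bonds of 7 are cut at once, giving 2,6-dibromide 4 (double Stille coupling).
4. Dibromide 4 comes from 3-hydroxy-5-methoxybenzaldehyde 1, which already carries the OH/OMe differentiation. Bromination goes to the two positions para to an oxygen.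
5. Both benzene rings are purchased and no protecting groups are used.

Assumption: the target has no stereocentre, its alkenes carry geminal methyls (no E/Z), and the aryl–benzofuran axis should rotate freely at room temperature. It is therefore achiral and "single enantiomer" needs no action.

## Route

Step 1
Reactants: 1 3-hydroxy-5-methoxybenzaldehyde; 2 N-bromosuccinimide
Product: 4 2,6-dibromo-3-hydroxy-5-methoxybenzaldehyde, via monobromide 3 (not isolated)
Conditions: NBS (2.05 equiv), MeCN, 0 °C → rt, dark
Reagents that add atoms: N-bromosuccinimide, O=C1CCC(=O)N1Br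
Why: In this electrophilic aromatic bromination C2 and C6 each lie para to one oxygen and ortho to the other, whereas C4 (ortho/ortho, between the oxygens) is the last site attacked in resorcinol-type rings, so two equivalents stop at the 2,6-dibromide and the aldehyde is untouched in the dark.

Step 2
Reactants: 4 2,6-dibromo-3-hydroxy-5-methoxybenzaldehyde; 5 tributyl(3-methylbut-2-en-1-yl)stannane
Product: 7 3-hydroxy-5-methoxy-2,6-bis(3-methylbut-2-en-1-yl)benzaldehyde, via monoprenyl bromide 6 (not isolated)
Conditions: 5 (2.6 equiv), Pd(PPh3)4 (10 mol %), degassed DMF, 100 °C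
Reagents that add atoms: tributyl(3-methylbut-2-en-1-yl)stannane, CCCC[Sn](CCCC)(CCCC)CC=C(C)C
Why: In this double Stille coupling the ortho-formyl group speeds oxidative addition into both C–Br bonds, the base-free medium tolerates ArOH and CHO, the aryl(η3-prenyl)palladium species reductively eliminates at its unsubstituted terminus to give the linear prenyl group, and whichever bromide reacts first the mono-coupled isomers converge on 7.

Step 3
Reactants: 7 3-hydroxy-5-methoxy-2,6-bis(3-methylbut-2-en-1-yl)benzaldehyde; 8 dimethyl (1-diazo-2-oxopropyl)phosphonate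
Product: 10 3-ethynyl-5-methoxy-2,4-bis(3-methylbut-2-en-1-yl)phenol, via diazoalkene 9 (not isolated)
Conditions: 8 (1.5 equiv), K2CO3 (3 equiv), MeOH, 0 °C → rt
Reagents that add atoms: dimethyl (1-diazo-2-oxopropyl)phosphonate, COP(=O)(OC)C(=[N+]=[N-])C(C)=O
Why: In this Seyferth–Gilbert homologation (Ohira–Bestmann variant) the phenoxide is meta to the CHO and does not deactivate it, and after HWE-type olefination and N2 loss the 1,2-H shift of the alkylidene carbene outruns any addition to the prenyl alkenes.

Step 4
Reactants: 10 3-ethynyl-5-methoxy-2,4-bis(3-methylbut-2-en-1-yl)phenol; 11 4-iodobenzene-1,3-diol (4-iodoresorcinol)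
Product: 13 2-[3-hydroxy-5-methoxy-2,6-bis(3-methylbut-2-en-1-yl)phenyl]-1-benzofuran-6-ol, via alkynylresorcinol 12 (not isolated)
Conditions: PdCl2(PPh3)2 (5 mol %), CuI (10 mol %), Et3N (4 equiv), degassed DMF, rt → 80 °C
Reagents that add atoms: 4-iodobenzene-1,3-diol, Oc1ccc(I)c(O)c1
Why: In this domino Sonogashira coupling / Pd–Cu-promoted 5-endo-dig hydroalkoxylation the linear alkyne keeps the C–C coupling away from the two ortho prenyl groups, only the OH ortho to the alkyne can close (placing the other OH at C6), and Pd/Cu with amine leaves the aryl 1,6-enyne units alone where Au or Pt π-acids would not.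

## Compound list
1 | 3-hydroxy-5-methoxybenzaldehyde | COc1cc(O)cc(C=O)c1 | starting material
2 | N-bromosuccinimide | O=C1CCC(=O)N1Br | starting material
3 | 2-bromo-5-hydroxy-3-methoxybenzaldehyde | COc1cc(O)cc(C=O)c1Br | intermediate (not isolated)
4 | 2,6-dibromo-3-hydroxy-5-methoxybenzaldehyde | COc1cc(O)c(Br)c(C=O)c1Br | intermediate
5 | tributyl(3-methylbut-2-en-1-yl)stannane | CCCC[Sn](CCCC)(CCCC)CC=C(C)C | starting material
6 | 2-bromo-5-hydroxy-3-methoxy-6-(3-methylbut-2-en-1-yl)benzaldehyde | COc1cc(O)c(CC=C(C)C)c(C=O)c1Br | intermediate (not isolated)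
7 | 3-hydroxy-5-methoxy-2,6-bis(3-methylbut-2-en-1-yl)benzaldehyde | COc1cc(O)c(CC=C(C)C)c(C=O)c1CC=C(C)C | intermediate
8 | dimethyl (1-diazo-2-oxopropyl)phosphonate | COP(=O)(OC)C(=[N+]=[N-])C(C)=O | starting material
9 | 3-(2-diazoethenyl)-5-methoxy-2,4-bis(3-methylbut-2-en-1-yl)phenol | COc1cc(O)c(CC=C(C)C)c(C=C=[N+]=[N-])c1CC=C(C)C | intermediate (not isolated)
10 | 3-ethynyl-5-methoxy-2,4-bis(3-methylbut-2-en-1-yl)phenol | COc1cc(O)c(CC=C(C)C)c(C#C)c1CC=C(C)C | intermediate
11 | 4-iodobenzene-1,3-diol | Oc1ccc(I)c(O)c1 | starting material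
12 | 4-{[3-hydroxy-5-methoxy-2,6-bis(3-methylbut-2-en-1-yl)phenyl]ethynyl}benzene-1,3-diol | COc1cc(O)c(CC=C(C)C)c(C#Cc2ccc(O)cc2O)c1CC=C(C)C | intermediate (not isolated)
13 | 2-[3-hydroxy-5-methoxy-2,6-bis(3-methylbut-2-en-1-yl)phenyl]-1-benzofuran-6-ol (C25H28O4, achiral) | COc1cc(O)c(CC=C(C)C)c(-c2cc3ccc(O)cc3o2)c1CC=C(C)C | target

## Step count and risks
Total step count: 4. Longest linear sequence: 4 (1 → 4 → 7 → 10 → 13).

**Highest risk, step 2.** The double prenyl transfer acts on a crowded bromide that carries a free phenol. It may stall after one coupling or give some reverse-prenyl (γ) product.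
- The fallback sets out from 4 and comes back at 7.
- It replaces direct prenyl transfer with allylation followed by olefin metathesis.
- Compound 4 is coupled with allyltributylstannane, which is smaller, transmetalates faster and has no α/γ ambiguity. With Pd(PPh3)4 in DMF at 90 °C this gives 3-hydroxy-5-methoxy-2,6-di(prop-2-en-1-yl)benzaldehyde F1.
- Double cross-metathesis of F1 with excess 2-methylbut-2-ene (Grubbs second-generation catalyst, CH2Cl2, 40 °C) gives 7.
- The two allyl groups are meta to each other, so ring-closing metathesis cannot compete. Free ArOH and CHO are tolerated.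

**Second risk, step 4.** Free, electron-rich 4-iodoresorcinol may deiodinate or oxidise. Ring closure next to two ortho prenyl groups may also stop at 12.
- The fallback sets out from 10 and 11 and comes back at 12, which goes on to 13.
- It replaces the unprotected domino process with a protected, stepwise sequence that closes the ring anionically.
- Compound 11 is acetylated (Ac2O, pyridine, CH2Cl2) to 4-iodobenzene-1,3-diyl diacetate F3, a more robust and more reactive iodide.
- F3 is coupled with 10 at room temperature (PdCl2(PPh3)2, CuI, Et3N, THF). The isolated product is 4-{[3-hydroxy-5-methoxy-2,6-bis(3-methylbut-2-en-1-yl)phenyl]ethynyl}benzene-1,3-diyl diacetate F4. Any acetyl scrambling onto the free phenol is harmless.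
- K2CO3/MeOH then releases 12, which is closed without transition metals by Cs2CO3 in DMF at 80 °C to give 13.

**Third risk, step 3.** The 2,6-dialkylated aldehyde may add the diazophosphonate anion too slowly.
- The fallback sets out from 7 and comes back at 10.
- It replaces the diazo route with a Corey–Fuchs sequence.
- Ramirez olefination of 7 (CBr4, PPh3, Et3N, CH2Cl2, 0 °C) gives 3-(2,2-dibromoethenyl)-5-methoxy-2,4-bis(3-methylbut-2-en-1-yl)phenol F2.
- F2 is treated with n-BuLi (3.3 equiv, the first taken up by the phenol) in THF at −78 °C. Br/Li exchange and Fritsch–Buttenberg–Wiechell rearrangement follow, and a proton quench gives 10.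

Further compounds
F1 | step 2 | 3-hydroxy-5-methoxy-2,6-di(prop-2-en-1-yl)benzaldehyde | COc1cc(O)c(CC=C)c(C=O)c1CC=C
F2 | step 3 | 3-(2,2-dibromoethenyl)-5-methoxy-2,4-bis(3-methylbut-2-en-1-yl)phenol | COc1cc(O)c(CC=C(C)C)c(C=C(Br)Br)c1CC=C(C)C
F3 | step 4 | 4-iodobenzene-1,3-diyl diacetate | CC(=O)Oc1ccc(I)c(OC(C)=O)c1
F4 | step 4 | 4-{[3-hydroxy-5-methoxy-2,6-bis(3-methylbut-2-en-1-yl)phenyl]ethynyl}benzene-1,3-diyl diacetate | COc1cc(O)c(CC=C(C)C)c(C#Cc2ccc(OC(C)=O)cc2OC(C)=O)c1CC=C(C)C
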